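**Strategy.** Ring C (O1, C2, C3, C4, C4a, C8a) is not closed directly. It is grown from a racemic benzofuran-3(2H)-one that already carries the aryl group and a bromomethyl group on its quaternary C2. A radical 1,2-acyl shift (Dowd–Beckwith) moves the C4 carbonyl from C2 onto the exocyclic CH2, which becomes C3, and leaves a planar, benzylic, O1-substituted radical at C2. Both enantiomers of the precursor therefore converge, and hydrogen-atom transfer from a homochiral thiol should set the single (2S) stereocentre in the same operation. The feature exploited is the C4 ketone flanked by the C3 methylene and the O1- and aryl-bearing C2.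

Key step: step 5

Remark 1: compound 1 (the deoxybenzoin used for genistein manufacture) is taken as commercially available; "prenyl" means 3-methylbut-2-en-1-yl and MOM means methoxymethyl.
Remark 2: the D-mannose-derived thiol is assumed to deliver hydrogen to the face of radical 11 that gives 2S; if the opposite sense were found, the enantiomeric thiol from L-mannose would be used.

Step 1
Reactants: 1 2-(4-hydroxyphenyl)-1-(2,4,6-trihydroxyphenyl)ethan-1-one; 2 prenyl bromide (2.2 equiv)
Product: 3 2-(4-hydroxyphenyl)-1-[2,4,6-trihydroxy-3,5-diprenylphenyl]ethan-1-one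
Conditions: DBU (2.2 equiv), THF, 0 °C to rt
Reagents that add atoms: prenyl bromide, CC(C)=CCBr
Why: The acylphloroglucinol ring is the most acidic site and its phenolate should react with the soft allylic bromide at both free ring carbons (phenolate C-alkylation, C-prenylation of an acylphloroglucinol), while the less acidic ring B phenol stays protonated under the amidine base; mono-, geminal and O-prenylated by-products are removed by chromatography.

Step 2
Reactants: 3 2-(4-hydroxyphenyl)-1-[2,4,6-trihydroxy-3,5-diprenylphenyl]ethan-1-one; 4 chloromethyl methyl ether (3.3 equiv)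
Product: 5 1-[2-hydroxy-4,6-bis(methoxymethoxy)-3,5-diprenylphenyl]-2-[4-(methoxymethoxy)phenyl]ethan-1-one
Conditions: MOMCl, i-Pr2NEt, CH2Cl2, 0 °C to rt
Reagents that add atoms: chloromethyl methyl ether, COCCl
Why: O-alkylation (Williamson-type acetal formation) should protect the 4'-OH, the para OH and one ortho OH, whereas the last ortho OH is hydrogen-bonded to the ketone and flanked by a prenyl group and stays free, as is usual for 2,4,6-trihydroxyaryl ketones with MOMCl and an amine base.

Step 3
Reactants: 5 1-[2-hydroxy-4,6-bis(methoxymethoxy)-3,5-diprenylphenyl]-2-[4-(methoxymethoxy)phenyl]ethan-1-one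
Product: 7 rac-4,6-bis(methoxymethoxy)-2-[4-(methoxymethoxy)phenyl]-5,7-diprenylbenzofuran-3(2H)-one, via α-bromo ketone 6 (not isolated)
Conditions: LiN(SiMe3)2 (2.1 equiv), THF, −78 °C; cannulated into BrCCl2CCl2Br (1.05 equiv), −78 °C to rt, argon
Reagents that add atoms: none
Why: The phenoxide–enolate dianion should be brominated at the enolate carbon by the positive-bromine donor (enolate α-halogenation; the reagent leaves prenyl alkenes alone and collapses to C2Cl4 and bromide), and the neighbouring phenoxide then displaces the benzylic bromide 5-exo-tet (intramolecular Williamson etherification) to close the furanone, the new C2 centre being racemic and enolisable, which is of no consequence.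

Step 4
Reactants: 7 rac-4,6-bis(methoxymethoxy)-2-[4-(methoxymethoxy)phenyl]-5,7-diprenylbenzofuran-3(2H)-one; 8 dibromomethane (10 equiv)
Product: 9 rac-2-(bromomethyl)-4,6-bis(methoxymethoxy)-2-[4-(methoxymethoxy)phenyl]-5,7-diprenylbenzofuran-3(2H)-one
Conditions: NaH (1.1 equiv), CH2Br2, THF–DMPU, 0 to 40 °C, argon
Reagents that add atoms: dibromomethane, BrCBr
Why: The stabilised tertiary enolate of 7 should be C-alkylated by excess dibromomethane (enolate alkylation, the standard preparation of α-bromomethyl ketones for Dowd–Beckwith chemistry) to give the quaternary C2 as a racemate that has no α-hydrogen and so cannot eliminate, the excess electrophile suppressing bridging of two enolates and argon protecting the air-sensitive enol.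

Step 5
Reactants: 9 rac-2-(bromomethyl)-4,6-bis(methoxymethoxy)-2-[4-(methoxymethoxy)phenyl]-5,7-diprenylbenzofuran-3(2H)-one
Product: 12 (2S)-5,7-bis(methoxymethoxy)-2-[4-(methoxymethoxy)phenyl]-6,8-diprenylchroman-4-one, via primary alkyl radical 10 (not isolated), via ring-expanded C2 radical 11 (not isolated)
Conditions: Et3SiH (2 equiv), 2,3,4,6-tetra-O-acetyl-1-thio-β-D-mannopyranose (10 mol %), t-BuON=NOt-Bu (5 mol %, in portions), 1,2-epoxybutane (5 equiv), 1,4-dioxane–hexane, 60 °C, argon
Reagents that add atoms: none
Why: Proposed new method: the triethylsilyl radical abstracts bromine from 9, the primary radical 10 adds 3-exo-trig to the C3 ketone, and the cyclopropyloxy radical opens by β-scission of the old C2–C3 bond (net 1,2-acyl shift, Dowd–Beckwith ring expansion), so the five-membered furanone becomes the six-membered pyranone with the new CH2 as C3 and the benzylic, O1-substituted radical 11 at C2. The closest known reaction types are the Dowd–Beckwith expansion of α-(bromomethyl) cycloalkanones and the thiol-catalysed (polarity-reversal) reduction of alkyl halides by silanes, in which homochiral carbohydrate thiols are known to transfer hydrogen enantioselectively to cyclic α-oxyalkyl radicals; their combination in one chain is new. Radical 11 is planar, so both enantiomers of 9 converge, and the only stereocentre (C2) should be set by hydrogen-atom transfer from the S–H of the sugar thiol to one face of 11, Et3SiH being too poor a donor towards this stabilised nucleophilic radical to compete. The acyl shift must outrun premature reduction and 1,2-aryl shift of 10, which the low thiol loading, the relief of five-ring strain and the stabilisation of 11 should secure. Bromine abstraction must outrun silyl or thiyl attack on the prenyl groups, which the much faster halogen abstraction should secure, and the epoxide traps Et3SiBr before it can cleave the MOM ethers.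

Step 6
Reactants: 12 (2S)-5,7-bis(methoxymethoxy)-2-[4-(methoxymethoxy)phenyl]-6,8-diprenylchroman-4-one
Product: 13 (2S)-6,8-diprenylnaringenin
Conditions: HCl (1.25 M in MeOH), 30–35 °C
Reagents that add atoms: none
Why: Acid-catalysed acetal exchange with methanol should remove the three MOM groups as dimethoxymethane, the base-free medium avoiding the retro-oxa-Michael ring opening that would racemise C2 and the mild temperature sparing the prenyl groups from cyclisation onto the neighbouring phenols.

**Compound list**

1 | 2-(4-hydroxyphenyl)-1-(2,4,6-trihydroxyphenyl)ethan-1-one | O=C(Cc1ccc(O)cc1)c1c(O)cc(O)cc1O | starting material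
2 | prenyl bromide (1-bromo-3-methylbut-2-ene) | CC(C)=CCBr | starting material
3 | 2-(4-hydroxyphenyl)-1-[2,4,6-trihydroxy-3,5-diprenylphenyl]ethan-1-one | O=C(Cc1ccc(O)cc1)c1c(O)c(CC=C(C)C)c(O)c(CC=C(C)C)c1O | intermediate
4 | chloromethyl methyl ether | COCCl | starting material
5 | 1-[2-hydroxy-4,6-bis(methoxymethoxy)-3,5-diprenylphenyl]-2-[4-(methoxymethoxy)phenyl]ethan-1-one | O=C(Cc1ccc(OCOC)cc1)c1c(O)c(CC=C(C)C)c(OCOC)c(CC=C(C)C)c1OCOC | intermediate
6 | rac-2-bromo-1-[2-hydroxy-4,6-bis(methoxymethoxy)-3,5-diprenylphenyl]-2-[4-(methoxymethoxy)phenyl]ethan-1-one (present as its lithium phenoxide) | O=C(C(Br)c1ccc(OCOC)cc1)c1c(O)c(CC=C(C)C)c(OCOC)c(CC=C(C)C)c1OCOC | intermediate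
7 | rac-4,6-bis(methoxymethoxy)-2-[4-(methoxymethoxy)phenyl]-5,7-diprenylbenzofuran-3(2H)-one | O=C1C(c2ccc(OCOC)cc2)Oc2c(CC=C(C)C)c(OCOC)c(CC=C(C)C)c(OCOC)c12 | intermediate
8 | dibromomethane | BrCBr | starting material
9 | rac-2-(bromomethyl)-4,6-bis(methoxymethoxy)-2-[4-(methoxymethoxy)phenyl]-5,7-diprenylbenzofuran-3(2H)-one | O=C1C(CBr)(c2ccc(OCOC)cc2)Oc2c(CC=C(C)C)c(OCOC)c(CC=C(C)C)c(OCOC)c12 | intermediate
10 | primary alkyl radical (exocyclic CH2 radical on C2 of the benzofuranone) | [CH2]C1(c2ccc(OCOC)cc2)Oc2c(CC=C(C)C)c(OCOC)c(CC=C(C)C)c(OCOC)c2C1=O | intermediate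
11 | ring-expanded 4-oxochroman-2-yl radical (radical at C2) | O=C1C[C](c2ccc(OCOC)cc2)Oc2c(CC=C(C)C)c(OCOC)c(CC=C(C)C)c(OCOC)c12 | intermediate
12 | (2S)-5,7-bis(methoxymethoxy)-2-[4-(methoxymethoxy)phenyl]-6,8-diprenylchroman-4-one | CC(C)=CCc1c(OCOC)c(CC=C(C)C)c2c(c1OCOC)C(=O)C[C@@H](c1ccc(OCOC)cc1)O2 | intermediate
13 | (2S)-6,8-diprenylnaringenin, (2S)-5,7-dihydroxy-2-(4-hydroxyphenyl)-6,8-diprenylchroman-4-one | CC(C)=CCc1c(O)c(CC=C(C)C)c2c(c1O)C(=O)C[C@@H](c1ccc(O)cc1)O2 | target

**Step count.** Total: 6 steps. Longest linear sequence: 6 steps (1 → 3 → 5 → 7 → 9 → 12 → 13).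

**Steps most likely to fail**

Step 5 (bears the label). What may go wrong is poor facial discrimination in the hydrogen transfer to radical 11, loss of enantiopurity by reversible thiyl abstraction of the C2 hydrogen, reduction of radical 10 before the acyl shift, or thiyl-mediated isomerisation of the prenyl double bonds. The fallback uses known chemistry and sets out from 9. A conventional non-selective Dowd–Beckwith expansion with (Me3Si)3SiH (slow addition) and AIBN in toluene at 80 °C should give the racemic protected flavanone F1. Preparative HPLC on a cellulose-carbamate chiral stationary phase then separates 12 from its (2R) enantiomer F2, and the route is rejoined at 12.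

Step 4. What may go wrong is O-alkylation of the ambident enolate, bridging of two enolates by one dibromomethane, or air oxidation of the enol during the reaction. The fallback sets out from 7. A C-selective aldol addition to formaldehyde (paraformaldehyde, catalytic Et3N, THF, rt) should give the 2-(hydroxymethyl) ketone F3. Garegg–Samuelsson iodination (PPh3, imidazole, I2, toluene, 60 °C) should convert it into the 2-(iodomethyl) ketone F4. F4 is then submitted to the conditions of step 5, where iodine abstraction gives the same radical 10, and the route is rejoined at 12.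

Step 3. What may go wrong is over-bromination through proton exchange between the bromo ketone and unreacted enolate, or bromine transfer to the electron-rich phenoxide ring. The fallback sets out from 5. Hydroxylation of the dianion (LiN(SiMe3)2, THF, −78 °C, then 2-(phenylsulfonyl)-3-phenyloxaziridine) should give the α-hydroxy ketone F5. Mitsunobu cyclodehydration by the free ortho phenol (PPh3, DIAD, THF, 0 °C) should then close the furanone, and the route is rejoined at 7.

**Further compounds**

F1 | step 5 | racemic 5,7-bis(methoxymethoxy)-2-[4-(methoxymethoxy)phenyl]-6,8-diprenylchroman-4-one | CC(C)=CCc1c(OCOC)c(CC=C(C)C)c2c(c1OCOC)C(=O)CC(c1ccc(OCOC)cc1)O2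
F2 | step 5 | (2R)-5,7-bis(methoxymethoxy)-2-[4-(methoxymethoxy)phenyl]-6,8-diprenylchroman-4-one | CC(C)=CCc1c(OCOC)c(CC=C(C)C)c2c(c1OCOC)C(=O)C[C@H](c1ccc(OCOC)cc1)O2
F3 | step 4 | rac-2-(hydroxymethyl)-4,6-bis(methoxymethoxy)-2-[4-(methoxymethoxy)phenyl]-5,7-diprenylbenzofuran-3(2H)-one | O=C1C(CO)(c2ccc(OCOC)cc2)Oc2c(CC=C(C)C)c(OCOC)c(CC=C(C)C)c(OCOC)c12
F4 | step 4 | rac-2-(iodomethyl)-4,6-bis(methoxymethoxy)-2-[4-(methoxymethoxy)phenyl]-5,7-diprenylbenzofuran-3(2H)-one | O=C1C(CI)(c2ccc(OCOC)cc2)Oc2c(CC=C(C)C)c(OCOC)c(CC=C(C)C)c(OCOC)c12
F5 | step 3 | rac-2-hydroxy-1-[2-hydroxy-4,6-bis(methoxymethoxy)-3,5-diprenylphenyl]-2-[4-(methoxymethoxy)phenyl]ethan-1-one | O=C(C(O)c1ccc(OCOC)cc1)c1c(O)c(CC=C(C)C)c(OCOC)c(CC=C(C)C)c1OCOC
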